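## Retrosynthetic overview

1. Target 25 ⇐ removal of two MOM ethers ⇐ aromatic Claisen rearrangement of a 4'-O-prenyl ether, which puts the 1,1-dimethylallyl group on C-5' and frees 4'-OH.
2. Ring C (the pyran) ⇐ intramolecular CuI-catalysed aryl C–O coupling of a (2R)-2-aryl-3-(2-bromoaryl)propan-1-ol (O1–C8a bond).
3. C-3 stereocenter and C3–C4 bond ⇐ Evans alkylation of the ring B arylacetyl imide of (R)-4-benzyloxazolidin-2-one with a ring A benzyl bromide; LiBH4 then releases the alcohol.
4. Ring B arylacetic acid ⇐ 2,3,4-trihydroxybenzaldehyde by O-differentiation in order of acidity (4-O-prenyl, 3-O-MOM, 2-O-Me) and one-carbon homologation with TosMIC.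
5. Rings A and B are bought as benzenes; ring C is the only ring formed, after the stereocenter is set.

Assumption: the SMILES is read as the (3R)-isoflavan, and compounds 1, 2, 12 and 15 are taken as commercial. Abbreviations: prenyl = 3-methylbut-2-en-1-yl, MOM = methoxymethyl.

## Route

Step 1
Reactants: 1 2,3,4-trihydroxybenzaldehyde; 2 prenyl bromide
Product: 3 2,3-dihydroxy-4-(prenyloxy)benzaldehyde
Conditions: Li2CO3 (1.5 equiv), DMF, 45 °C
Reagents that add atoms: none
Why: Williamson etherification in which the weak base ionises only the 4-OH (para to the formyl group, most acidic, not chelated), so the prenyl group goes on O-4.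

Step 2
Reactants: 3 2,3-dihydroxy-4-(prenyloxy)benzaldehyde
Product: 6 2-methoxy-3-(methoxymethoxy)-4-(prenyloxy)benzaldehyde, via disodium dianion 4 (not isolated), via sodium phenoxide 5 (not isolated)
Conditions: NaH (2.2 equiv), DMF, 0 °C; MOMCl (1.0 equiv), −20 to 0 °C; then MeI (3 equiv), rt
Reagents that add atoms: chloromethyl methyl ether (MOMCl), COCCl; iodomethane (MeI), CI
Why: Two Williamson etherifications steered by dianion regioselectivity: the 3-phenoxide, not conjugated to the formyl group, is the more nucleophilic and takes the single equivalent of MOMCl, and the remaining chelated 2-phenoxide is then methylated in the same flask.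

Step 3
Reactants: 6 2-methoxy-3-(methoxymethoxy)-4-(prenyloxy)benzaldehyde
Product: 8 [2-methoxy-3-(methoxymethoxy)-4-(prenyloxy)phenyl]acetonitrile, via tosyl-oxazoline adduct 7 (not isolated)
Conditions: TosMIC, KOt-Bu (2.5 equiv), DME, −40 °C; then MeOH, reflux
Reagents that add atoms: tosylmethyl isocyanide (TosMIC), Cc1ccc(cc1)S(=O)(=O)C[N+]#[C-]
Why: van Leusen reductive cyanation: the TosMIC anion adds to the aldehyde and closes to the tosyl-oxazoline, and methanolysis expels sulfinate and formate to leave the homologated nitrile under purely basic conditions that spare the MOM and prenyl ethers.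

Step 4
Reactants: 8 [2-methoxy-3-(methoxymethoxy)-4-(prenyloxy)phenyl]acetonitrile
Product: 11 [2-methoxy-3-(methoxymethoxy)-4-(prenyloxy)phenyl]acetic acid, via primary amide 9 (not isolated), via potassium carboxylate 10 (not isolated)
Conditions: KOH, EtOH/H2O (2:1), reflux; then 1 M HCl, 0 °C, to pH 3
Reagents that add atoms: water, O; potassium hydroxide, [K+].[OH-]
Why: Base hydrolysis of the nitrile, which the acid-labile MOM and prenyl ethers tolerate, with only a brief cold acidification to free the acid.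

Step 5
Reactants: 11 [2-methoxy-3-(methoxymethoxy)-4-(prenyloxy)phenyl]acetic acid; 12 (R)-4-benzyl-1,3-oxazolidin-2-one
Product: 14 (4R)-4-benzyl-3-{[2-methoxy-3-(methoxymethoxy)-4-(prenyloxy)phenyl]acetyl}-1,3-oxazolidin-2-one, via mixed pivalic anhydride 13 (not isolated)
Conditions: t-BuCOCl, Et3N, THF, −20 °C; then LiCl, 12, rt
Reagents that add atoms: none
Why: N-acylation of the auxiliary through the mixed pivalic anhydride, which is attacked at the less hindered arylacetyl carbonyl by the LiCl/Et3N-activated oxazolidinone.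

Step 6
Reactants: 15 2-bromo-4-hydroxybenzaldehyde
Product: 16 2-bromo-4-(methoxymethoxy)benzaldehyde
Conditions: MOMCl, i-Pr2NEt, CH2Cl2, 0 °C to rt
Reagents that add atoms: chloromethyl methyl ether (MOMCl), COCCl
Why: O-alkylation of the only phenol as its MOM ether, a group that survives every basic and reductive step ahead and leaves together with the ring B MOM group at the end.

Step 7
Reactants: 16 2-bromo-4-(methoxymethoxy)benzaldehyde
Product: 17 [2-bromo-4-(methoxymethoxy)phenyl]methanol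
Conditions: NaBH4, MeOH, 0 °C
Reagents that add atoms: none
Why: Simple hydride reduction of the aldehyde that leaves the aryl bromide and the acetal alone.

Step 8
Reactants: 17 [2-bromo-4-(methoxymethoxy)phenyl]methanol
Product: 18 2-bromo-1-(bromomethyl)-4-(methoxymethoxy)benzene
Conditions: CBr4, PPh3, CH2Cl2, 0 °C
Reagents that add atoms: tetrabromomethane (CBr4), BrC(Br)(Br)Br
Why: Appel bromination under neutral conditions, so the MOM ether is kept, and the ortho bromine tempers the lability of this electron-rich benzyl bromide.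

Step 9
Reactants: 14 (4R)-4-benzyl-3-{[2-methoxy-3-(methoxymethoxy)-4-(prenyloxy)phenyl]acetyl}-1,3-oxazolidin-2-one; 18 2-bromo-1-(bromomethyl)-4-(methoxymethoxy)benzene
Product: 20 (4R)-4-benzyl-3-{(2R)-3-[2-bromo-4-(methoxymethoxy)phenyl]-2-[2-methoxy-3-(methoxymethoxy)-4-(prenyloxy)phenyl]propanoyl}-1,3-oxazolidin-2-one, via sodium Z-enolate 19 (not isolated)
Conditions: NaN(SiMe3)2, THF, −78 °C; then 18, −78 to −20 °C
Reagents that add atoms: none
Why: Evans asymmetric alkylation: the chelated sodium Z-enolate is shielded on one face by the benzyl group of the (R)-auxiliary, so the benzyl bromide adds from the other face and sets the new α-center as (R), the future C-3.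

Step 10
Reactants: 20 (4R)-4-benzyl-3-{(2R)-3-[2-bromo-4-(methoxymethoxy)phenyl]-2-[2-methoxy-3-(methoxymethoxy)-4-(prenyloxy)phenyl]propanoyl}-1,3-oxazolidin-2-one
Product: 21 (2R)-3-[2-bromo-4-(methoxymethoxy)phenyl]-2-[2-methoxy-3-(methoxymethoxy)-4-(prenyloxy)phenyl]propan-1-ol
Conditions: LiBH4, H2O (2 equiv), Et2O/THF, 0 °C
Reagents that add atoms: none
Why: Reductive cleavage of the imide by borohydride is fast and not basic enough to epimerise the α-aryl center, and it leaves the aryl bromide, acetals and prenyl ether untouched.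

Step 11
Reactants: 21 (2R)-3-[2-bromo-4-(methoxymethoxy)phenyl]-2-[2-methoxy-3-(methoxymethoxy)-4-(prenyloxy)phenyl]propan-1-ol
Product: 22 (3R)-7-(methoxymethoxy)-3-[2-methoxy-3-(methoxymethoxy)-4-(prenyloxy)phenyl]-3,4-dihydro-2H-chromene
Conditions: CuI (10 mol %), 3,4,7,8-tetramethyl-1,10-phenanthroline (20 mol %), Cs2CO3, toluene, 110 °C
Reagents that add atoms: none
Why: Intramolecular Ullmann-type C–O coupling in which the tethered alkoxide closes the six-membered ring onto the aryl bromide; the copper catalyst does not ionise the prenyl ether and C-3 is not involved.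

Step 12
Reactants: 22 (3R)-7-(methoxymethoxy)-3-[2-methoxy-3-(methoxymethoxy)-4-(prenyloxy)phenyl]-3,4-dihydro-2H-chromene
Product: 24 4-[(3R)-7-(methoxymethoxy)-3,4-dihydro-2H-chromen-3-yl]-3-methoxy-2-(methoxymethoxy)-6-(2-methylbut-3-en-2-yl)phenol, via cyclohexadienone 23 (not isolated)
Conditions: degassed EtOH/H2O (4:1), sealed tube, 130 °C
Reagents that add atoms: none
Why: Aromatic Claisen rearrangement ([3,3]-sigmatropic, water-accelerated): C-3' is blocked by the MOM ether, so the prenyl group migrates with allylic inversion to C-5' and the dienone tautomerises to the phenol, leaving C-3 untouched.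

Step 13
Reactants: 24 4-[(3R)-7-(methoxymethoxy)-3,4-dihydro-2H-chromen-3-yl]-3-methoxy-2-(methoxymethoxy)-6-(2-methylbut-3-en-2-yl)phenol
Product: 25 4-[(3R)-7-hydroxy-3,4-dihydro-2H-chromen-3-yl]-3-methoxy-6-(2-methylbut-3-en-2-yl)benzene-1,2-diol
Conditions: 3 M aq HCl, MeOH, argon, 40 °C
Reagents that add atoms: none
Why: Acid-catalysed acetal methanolysis removes both MOM groups, while the monosubstituted alkene, the aryl methyl ether and the non-acidic C-3 center are inert to dilute acid at this temperature.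

## Compound list

1 | 2,3,4-trihydroxybenzaldehyde | O=Cc1ccc(O)c(O)c1O | starting material
2 | prenyl bromide (1-bromo-3-methylbut-2-ene) | CC(C)=CCBr | starting material
3 | 2,3-dihydroxy-4-(prenyloxy)benzaldehyde | O=Cc1ccc(OCC=C(C)C)c(O)c1O | intermediate
4 | disodium 2,3-diolate (dianion) of 3 | O=Cc1ccc(OCC=C(C)C)c([O-])c1[O-].[Na+].[Na+] | intermediate
5 | sodium 6-formyl-2-(methoxymethoxy)-3-(prenyloxy)phenolate | O=Cc1ccc(OCC=C(C)C)c(OCOC)c1[O-].[Na+] | intermediate
6 | 2-methoxy-3-(methoxymethoxy)-4-(prenyloxy)benzaldehyde | O=Cc1ccc(OCC=C(C)C)c(OCOC)c1OC | intermediate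
7 | 5-[2-methoxy-3-(methoxymethoxy)-4-(prenyloxy)phenyl]-4-tosyl-4,5-dihydro-1,3-oxazole (racemic adduct) | Cc1ccc(cc1)S(=O)(=O)C2N=COC2c3ccc(OCC=C(C)C)c(OCOC)c3OC | intermediate
8 | [2-methoxy-3-(methoxymethoxy)-4-(prenyloxy)phenyl]acetonitrile | N#CCc1ccc(OCC=C(C)C)c(OCOC)c1OC | intermediate
9 | 2-[2-methoxy-3-(methoxymethoxy)-4-(prenyloxy)phenyl]acetamide | NC(=O)Cc1ccc(OCC=C(C)C)c(OCOC)c1OC | intermediate
10 | potassium [2-methoxy-3-(methoxymethoxy)-4-(prenyloxy)phenyl]acetate | [K+].[O-]C(=O)Cc1ccc(OCC=C(C)C)c(OCOC)c1OC | intermediate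
11 | [2-methoxy-3-(methoxymethoxy)-4-(prenyloxy)phenyl]acetic acid | OC(=O)Cc1ccc(OCC=C(C)C)c(OCOC)c1OC | intermediate
12 | (R)-4-benzyl-1,3-oxazolidin-2-one | O=C1OC[C@@H](Cc2ccccc2)N1 | starting material
13 | mixed anhydride of 11 with pivalic acid | CC(C)(C)C(=O)OC(=O)Cc1ccc(OCC=C(C)C)c(OCOC)c1OC | intermediate
14 | (4R)-4-benzyl-3-{[2-methoxy-3-(methoxymethoxy)-4-(prenyloxy)phenyl]acetyl}-1,3-oxazolidin-2-one | O=C1OC[C@@H](Cc2ccccc2)N1C(=O)Cc3ccc(OCC=C(C)C)c(OCOC)c3OC | intermediate
15 | 2-bromo-4-hydroxybenzaldehyde | O=Cc1ccc(O)cc1Br | starting material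
16 | 2-bromo-4-(methoxymethoxy)benzaldehyde | O=Cc1ccc(OCOC)cc1Br | intermediate
17 | [2-bromo-4-(methoxymethoxy)phenyl]methanol | OCc1ccc(OCOC)cc1Br | intermediate
18 | 2-bromo-1-(bromomethyl)-4-(methoxymethoxy)benzene | BrCc1ccc(OCOC)cc1Br | intermediate
19 | sodium (Z)-enolate of 14 (O and aryl cis, 4R auxiliary) | O=C1OC[C@@H](Cc2ccccc2)N1/C([O-])=C/c3ccc(OCC=C(C)C)c(OCOC)c3OC.[Na+] | intermediate
20 | (4R)-4-benzyl-3-{(2R)-3-[2-bromo-4-(methoxymethoxy)phenyl]-2-[2-methoxy-3-(methoxymethoxy)-4-(prenyloxy)phenyl]propanoyl}-1,3-oxazolidin-2-one | O=C1OC[C@@H](Cc2ccccc2)N1C(=O)[C@H](Cc3ccc(OCOC)cc3Br)c4ccc(OCC=C(C)C)c(OCOC)c4OC | intermediate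
21 | (2R)-3-[2-bromo-4-(methoxymethoxy)phenyl]-2-[2-methoxy-3-(methoxymethoxy)-4-(prenyloxy)phenyl]propan-1-ol | OC[C@H](Cc1ccc(OCOC)cc1Br)c1ccc(OCC=C(C)C)c(OCOC)c1OC | intermediate
22 | (3R)-7-(methoxymethoxy)-3-[2-methoxy-3-(methoxymethoxy)-4-(prenyloxy)phenyl]-3,4-dihydro-2H-chromene | CC(C)=CCOc1ccc([C@@H]2COc3cc(OCOC)ccc3C2)c(OC)c1OCOC | intermediate
23 | 4-[(3R)-7-(methoxymethoxy)chroman-3-yl]-3-methoxy-2-(methoxymethoxy)-6-(2-methylbut-3-en-2-yl)cyclohexa-2,4-dien-1-one (C-6 unassigned) | C=CC(C)(C)C1C=C([C@@H]2COc3cc(OCOC)ccc3C2)C(OC)=C(OCOC)C1=O | intermediate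
24 | 4-[(3R)-7-(methoxymethoxy)-3,4-dihydro-2H-chromen-3-yl]-3-methoxy-2-(methoxymethoxy)-6-(2-methylbut-3-en-2-yl)phenol | C=CC(C)(C)c1cc([C@@H]2COc3cc(OCOC)ccc3C2)c(OC)c(OCOC)c1O | intermediate
25 | 4-[(3R)-7-hydroxy-3,4-dihydro-2H-chromen-3-yl]-3-methoxy-6-(2-methylbut-3-en-2-yl)benzene-1,2-diol | C=CC(C)(C)c1cc([C@@H]2COc3cc(O)ccc3C2)c(OC)c(O)c1O | target

## Step count and risks

Total step count: 13. Longest linear sequence: 10 steps (steps 1–5 and 9–13, from 1); the ring A bromide takes 3 steps (6–8) and joins at step 9.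

Step 2 is the first risk, because any MOM on O-2 or double alkylation gives isomers that are hard to separate. The fallback sets out from 1 and comes back at 6, fixing each oxygen by a ketal instead of by dianion reactivity. Heating 1 with dichlorodiphenylmethane in diphenyl ether at 170 °C ties O-3 and O-4 together and leaves only the chelated 2-OH, giving 4-hydroxy-2,2-diphenyl-1,3-benzodioxole-5-carbaldehyde F1. MeI/K2CO3 in DMF gives 4-methoxy-2,2-diphenyl-1,3-benzodioxole-5-carbaldehyde F2, and AcOH/H2O at reflux releases 3,4-dihydroxy-2-methoxybenzaldehyde F3. Prenyl bromide 2 with Li2CO3 in DMF alkylates the OH para to the formyl group to give 3-hydroxy-2-methoxy-4-(prenyloxy)benzaldehyde F4, and MOMCl/i-Pr2NEt then gives 6.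

Step 11 is the second risk, since the copper-catalysed closure may stall or give hydrodebromination. The fallback sets out from 21 and comes back at 22, turning the bromide into a phenol and closing the ring at the alkyl carbon instead. Compound 21 is treated with n-BuLi (2.2 equiv, THF, −78 °C; alkoxide formation, then bromine–lithium exchange) and B(OMe)3 to give dimethyl {2-[(2R)-3-hydroxy-2-[2-methoxy-3-(methoxymethoxy)-4-(prenyloxy)phenyl]propyl]-5-(methoxymethoxy)phenyl}boronate F5. This is oxidised in the same flask with NaOH/H2O2 to 2-[(2R)-3-hydroxy-2-[2-methoxy-3-(methoxymethoxy)-4-(prenyloxy)phenyl]propyl]-5-(methoxymethoxy)phenol F6. Mitsunobu etherification (PPh3, DIAD, THF, 0 °C) at the primary carbinol then gives 22 without touching the stereocenter.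

Step 12 is the third risk, because the free ortho-(1,1-dimethylallyl)phenol can isomerise further (abnormal Claisen), cyclise to a dihydrobenzofuran or lose the prenyl group. The fallback sets out from 22 and comes back at 24, trapping the phenol as it forms. Compound 22 is heated in N,N-diethylaniline with Ac2O and NaOAc at 190 °C to give 4-[(3R)-7-(methoxymethoxy)-3,4-dihydro-2H-chromen-3-yl]-3-methoxy-2-(methoxymethoxy)-6-(2-methylbut-3-en-2-yl)phenyl acetate F7. K2CO3 in MeOH (rt, argon) then frees 24.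

## Further compounds

F1 | step 2 | 4-hydroxy-2,2-diphenyl-1,3-benzodioxole-5-carbaldehyde | O=Cc1ccc2OC(c3ccccc3)(c4ccccc4)Oc2c1O
F2 | step 2 | 4-methoxy-2,2-diphenyl-1,3-benzodioxole-5-carbaldehyde | O=Cc1ccc2OC(c3ccccc3)(c4ccccc4)Oc2c1OC
F3 | step 2 | 3,4-dihydroxy-2-methoxybenzaldehyde | O=Cc1ccc(O)c(O)c1OC
F4 | step 2 | 3-hydroxy-2-methoxy-4-(prenyloxy)benzaldehyde | O=Cc1ccc(OCC=C(C)C)c(O)c1OC
F5 | step 11 | dimethyl {2-[(2R)-3-hydroxy-2-[2-methoxy-3-(methoxymethoxy)-4-(prenyloxy)phenyl]propyl]-5-(methoxymethoxy)phenyl}boronate | COB(OC)c1cc(OCOC)ccc1C[C@@H](CO)c1ccc(OCC=C(C)C)c(OCOC)c1OC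
F6 | step 11 | 2-[(2R)-3-hydroxy-2-[2-methoxy-3-(methoxymethoxy)-4-(prenyloxy)phenyl]propyl]-5-(methoxymethoxy)phenol | Oc1cc(OCOC)ccc1C[C@@H](CO)c1ccc(OCC=C(C)C)c(OCOC)c1OC
F7 | step 12 | 4-[(3R)-7-(methoxymethoxy)-3,4-dihydro-2H-chromen-3-yl]-3-methoxy-2-(methoxymethoxy)-6-(2-methylbut-3-en-2-yl)phenyl acetate | C=CC(C)(C)c1cc([C@@H]2COc3cc(OCOC)ccc3C2)c(OC)c(OCOC)c1OC(C)=O
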